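Skeleton numbering: C1 is the bridgehead with benzoyl; C2 and C4 are the ketones on either side of quaternary C3; C5 is the bridgehead with geranyl; C9 is the one-carbon ketone bridge between C1 and C5. C6H2–C7H–C8Me2 is the three-carbon bridge from C5 to C1; C11H2–C12H joins C7 to C3; C13Me2, C14H(isopropenyl) and C15H2 complete the cyclopentane on C3–C12.
Cuts: first C13–C14 and C3–C12 (radical cascade), then C8–C1 and C7–C11 (prenyl transfer with ring closure), then C5–geranyl and the two aryl–prenyl bonds. This leads back to 2,4,6-trihydroxybenzophenone, prenyl bromide and geranyl bromide.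
Enabling feature: within ring C1–C8–C7–C6–C5–C9, the segment C6–C7–C8Me2 is a prenyl group of C5. Its CH carbon C7 has gained a second C5 unit through C11, and its CMe2 carbon C8 is bonded to the acyl-bearing carbon C1 of the former phloroglucinol ring C1–C2–C3–C4–C5–C9. This is the pattern left by dimethylallyl cation addition to an olefin followed by enol capture.
Ring order: the arene becomes the trione ring by dearomatising geranylation of the symmetric 3,5-diprenyl compound. The enzyme closes the second six-membered ring (bicyclo[3.3.1]nonane). Mn(OAc)3/Cu(OAc)2 then closes the homoadamantane cage (two seven-membered rings) through C3–C12, and last the cyclopentane through C13–C14.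
Stereochemistry: C5 comes from separation of the racemic dearomatised trione on a chiral phase; C7 from the enzyme; C1 from C5 through the bridge; C3, C12 and C14 from the cage geometry during the cascade; the geranyl E olefin is bought.

Key step: step 5

Assumption: a UbiA-type prenyltransferase with the chain, face and closure selectivity required exists among the homologues of plants that make 7-endo benzoyl congeners (Hypericum sampsonii, Clusia species), and it is identified by screening these, expressed in yeast, against the synthetic substrate. The enolised triones are drawn as one tautomer each.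

Step 1
Reactants: 1 2,4,6-trihydroxybenzophenone; 2 prenyl bromide (1-bromo-3-methylbut-2-ene)
Product: 3 2,4,6-trihydroxy-3,5-bis(3-methylbut-2-enyl)benzophenone
Conditions: 2 (2.1 equiv), KOH, H2O, 0 °C to rt
Reagents that add atoms: prenyl bromide 2, CC(C)=CCBr
Why: Aqueous-base C-alkylation of a phloroglucinolate (electrophilic aromatic substitution by an allylic bromide), in which hydrogen bonding of water to the phenolate oxygens steers the soft electrophile to the two free ring carbons; no stereocentre is formed.

Step 2
Reactants: 3 2,4,6-trihydroxy-3,5-bis(3-methylbut-2-enyl)benzophenone; 4 geranyl bromide ((2E)-1-bromo-3,7-dimethylocta-2,6-diene)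
Product: 5 rac-2-benzoyl-6-geranyl-3,5-dihydroxy-4,6-diprenylcyclohexa-2,4-dien-1-one
Conditions: NaOMe, MeOH, 0 °C; 4 (1.0 equiv) added slowly, to rt
Reagents that add atoms: geranyl bromide 4, CC(C)=CCC/C(C)=C/CBr
Why: Alkylative dearomatisation of the lupulone type, in which the two prenyl-bearing ring carbons of 3 are related by a time-averaged mirror plane, so C-geranylation at either gives the same constitution with prenyl and geranyl on the new quaternary C5 (formed racemic) and avoids the site ambiguity that an arene with one geranyl and one prenyl group would show toward prenyl bromide.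

Step 3
Reactants: 5 rac-2-benzoyl-6-geranyl-3,5-dihydroxy-4,6-diprenylcyclohexa-2,4-dien-1-one
Product: 6 (6S)-2-benzoyl-6-[(2E)-3,7-dimethylocta-2,6-dienyl]-3,5-dihydroxy-4,6-bis(3-methylbut-2-enyl)cyclohexa-2,4-dien-1-one
Conditions: preparative SFC on amylose tris(3,5-dimethylphenylcarbamate), CO2/MeOH with 0.1% HCO2H, 35 °C
Reagents that add atoms: none
Why: Chromatographic enantiomer separation on a polysaccharide phase, reliable here because quaternary C5 cannot racemise; the (S) enantiomer is assigned by comparing measured and computed ECD, and using it alone keeps the antipode from placing its geranyl 2,3-olefin where the enzyme expects the prenyl olefin and giving an isomer of the same mass.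

Step 4
Reactants: 2 prenyl bromide
Product: 7 dimethylallyl diphosphate (3-methylbut-2-enyl diphosphate), handled as the triammonium salt
Conditions: (Bu4N)3HP2O7, MeCN, rt; then sulfonate resin (NH4+ form), cellulose chromatography (iPrOH/MeCN/aq NH4HCO3)
Reagents that add atoms: tris(tetrabutylammonium) hydrogen diphosphate, CCCC[N+](CCCC)(CCCC)CCCC.CCCC[N+](CCCC)(CCCC)CCCC.CCCC[N+](CCCC)(CCCC)CCCC.OP(=O)([O-])OP(=O)([O-])[O-]
Why: SN2 displacement of a primary allylic bromide by the diphosphate trianion in a dipolar aprotic solvent is the standard entry to allylic diphosphates, and the cation exchange removes the lipophilic counter-ion that would disturb a membrane enzyme.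

Step 5
Reactants: 6 (6S)-2-benzoyl-6-geranyl-3,5-dihydroxy-4,6-diprenylcyclohexa-2,4-dien-1-one; 7 dimethylallyl diphosphate
Product: 9 (1R,5R,7R)-1-benzoyl-5-geranyl-4-hydroxy-8,8-dimethyl-3,7-diprenylbicyclo[3.3.1]non-3-ene-2,9-dione (C7 prenyl endo), via C8 tertiary cation 8 (not isolated)
Conditions: yeast microsomes carrying the selected membrane-bound UbiA-type aromatic prenyltransferase, 7 (3 equiv), MgCl2 (10 mM), Tris-HCl pH 7.5, DMSO (5 vol%), 30 °C
Reagents that add atoms: dimethylallyl diphosphate 7, CC(C)=CCOP(=O)(O)OP(=O)(O)O
Why: Magnesium-assisted ionisation of the C–O bond of 7 in the active site hands its CH2 terminus (C11) to olefin carbon C7 of the C5 prenyl chain of 6, the charge passes to tertiary C8 (cation 8), and enol carbon C1 closes C8–C1 with loss of the enol proton. The closest known reaction type is the prenylation–cyclisation by which UbiA-superfamily aromatic prenyltransferases convert dearomatised polyprenylated acylphloroglucinols into bicyclo[3.3.1]nonane-2,4,9-triones in plants, applied here to the benzoyl/geranyl member of that class. The one ring closed, C1–C8–C7–C6–C5–C9, forms in a 6-endo-trig mode with respect to the C7=C8 olefin (both olefin carbons become ring members), with the C1=C2 enol exocyclic to the new ring. C1 is fixed by C5, because the bridge C6–C7–C8 can span C5 and C1 only on the ring face that carries C6, whereas C7 is fixed by the protein, which must hold the chain in the boat-like fold so that anti addition of C11 and C1 across the olefin leaves C11 endo, directed at C3 (the chair-like fold would give the exo epimer). The step needs the prenyl and not the geranyl 2,3-olefin to react, C11 to arrive on the correct face of C7, and C1 rather than C3 or an enol oxygen to take the cation; the substrate contributes the single C5 configuration from step 3, which places the short and the long chain in different pockets, and a tether that limits capture to the atoms flanking C5, while the remaining choices rest with the active site and are the criteria of the screen.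

Step 6
Reactants: 9 (1R,5R,7R)-1-benzoyl-5-geranyl-4-hydroxy-8,8-dimethyl-3,7-diprenylbicyclo[3.3.1]non-3-ene-2,9-dione
Product: 13 CNP0110731.1 (1S,3S,5R,7R,12S,14S in the skeleton numbering), via C3 radical 10 (not isolated), via C13 radical 11 (not isolated), via 2-propyl radical 12 (not isolated)
Conditions: Mn(OAc)3·2H2O (2.2 equiv), Cu(OAc)2·H2O (1 equiv), degassed AcOH, rt
Reagents that add atoms: none
Why: This is an oxidative radical cyclisation of an enolised 1,3-diketone with trivalent manganese, well known for polyprenylated acylphloroglucinols: radical 10 can reach only the endo C7 prenyl group (the bridgehead geranyl chain is equatorial to the dione ring and cannot bridge to C3) and adds 7-exo-trig to C12 on the face of C3 that looks at C7, the equatorial C8 methyl turning the CMe2 end toward the C6/C4 side and so setting C12; tertiary radical 11 then closes 5-exo-trig on C14 of the C3 prenyl group through a chair-like transition state that puts the new radical centre trans to C11 and cis to H12, and divalent copper oxidises radical 12 to the less substituted olefin (isopropenyl), the monovalent copper being returned to Cu(OAc)2 by the second equivalent of Mn(OAc)3.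

Compound list
1 | 2,4,6-trihydroxybenzophenone | O=C(c1ccccc1)c1c(O)cc(O)cc1O | starting material
2 | prenyl bromide | CC(C)=CCBr | starting material
3 | 2,4,6-trihydroxy-3,5-bis(3-methylbut-2-enyl)benzophenone | CC(C)=CCc1c(O)c(CC=C(C)C)c(O)c(C(=O)c2ccccc2)c1O | intermediate
4 | geranyl bromide | CC(C)=CCC/C(C)=C/CBr | starting material
5 | rac-2-benzoyl-6-geranyl-3,5-dihydroxy-4,6-diprenylcyclohexa-2,4-dien-1-one (racemate) | CC(C)=CCC1=C(O)C(C/C=C(\C)CCC=C(C)C)(CC=C(C)C)C(=O)C(C(=O)c2ccccc2)=C1O | intermediate
6 | (6S)-2-benzoyl-6-geranyl-3,5-dihydroxy-4,6-diprenylcyclohexa-2,4-dien-1-one | CC(C)=CCC1=C(O)[C@@](C/C=C(\C)CCC=C(C)C)(CC=C(C)C)C(=O)C(C(=O)c2ccccc2)=C1O | intermediate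
7 | dimethylallyl diphosphate (drawn as the acid, handled as the triammonium salt) | CC(C)=CCOP(=O)(O)OP(=O)(O)O | intermediate
8 | enzyme-bound C8 tertiary cation: 6 with the C5 prenyl group replaced by CH2–CH(prenyl)–C+(CH3)2, C7 configured as in 9 | CC(C)=CCC1=C(O)[C@@](C/C=C(\C)CCC=C(C)C)(C[C@@H](CC=C(C)C)[C+](C)C)C(=O)C(C(=O)c2ccccc2)=C1O | intermediate
9 | (1R,5R,7R)-1-benzoyl-5-geranyl-4-hydroxy-8,8-dimethyl-3,7-diprenylbicyclo[3.3.1]non-3-ene-2,9-dione, C7 prenyl endo (axial, toward C3) | CC(C)=CCC3=C(O)[C@@]4(C/C=C(\C)CCC=C(C)C)C[C@@H](CC=C(C)C)C(C)(C)[C@](C(=O)c1ccccc1)(C4=O)C3=O | intermediate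
10 | C3 radical of the 2,4,9-trione derived from 9 | CC(C)=CC[C]3C(=O)[C@@]4(C/C=C(\C)CCC=C(C)C)C[C@@H](CC=C(C)C)C(C)(C)[C@](C(=O)c1ccccc1)(C4=O)C3=O | intermediate
11 | homoadamantane C13 radical (C3–C12 formed, C3 prenyl intact) | CC(C)=CC[C@@]23C(=O)[C@@]4(C/C=C(\C)CCC=C(C)C)C[C@@H](C[C@H]2[C](C)C)C(C)(C)[C@](C(=O)c1ccccc1)(C4=O)C3=O | intermediate
12 | 2-propyl radical on C14 (cyclopentane closed) | C[C](C)[C@@H]1C[C@@]23C(=O)[C@@]4(C/C=C(\C)CCC=C(C)C)C[C@@H](C[C@H]2C1(C)C)C(C)(C)[C@](C(=O)c1ccccc1)(C4=O)C3=O | intermediate
13 | CNP0110731.1: benzoyl (C1), geranyl (C5), 8,8,13,13-tetramethyl, 14-isopropenyl tetracyclo[7.3.1.1(3,11).0(3,7)]tetradecane-2,12,14-trione; C13 on the C4/C6 side, isopropenyl cis to H12 | C=C(C)[C@@H]1C[C@@]23C(=O)[C@@]4(C/C=C(\C)CCC=C(C)C)C[C@@H](C[C@H]2C1(C)C)C(C)(C)[C@](C(=O)c1ccccc1)(C4=O)C3=O | target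

Total steps: 6. Longest linear sequence: 5 (steps 1, 2, 3, 5, 6).

Steps most likely to fail

Step 5.
- What may go wrong: no homologue may turn the substrate over. Turnover may instead go with attack on the geranyl 2,3-olefin, delivery of C11 to the exo face, or closure at C3. Loss of activity of the membrane protein may also limit scale.
- Why not simply generate cation 8 with acid: a free cation 8 would be expected to close at the more nucleophilic C3 through the chair fold. The fallback therefore ties the C7 substituent to C3, which enforces both closure at C1 and the endo orientation.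
- Fallback: it sets out from 1 and comes back at 9.
 - 1 is C-geranylated with 4 (KOH, H2O) to 3-geranyl-2,4,6-trihydroxybenzophenone F1, which is C-prenylated with 2 to 3-geranyl-5-prenyl-2,4,6-trihydroxybenzophenone F2.
 - Addition–elimination of the anion of F2 (LiHMDS, THF) on the separately prepared 3-acetoxy-3-methyl-2-methylenebutanal F3 should give the dearomatised β,β-dimethyl enal F4. This has to be separated from the isomer alkylated at the prenyl-bearing carbon.
 - Concentrated HCl in THF then brings about conjugate addition of C1 to C8 and aldol closure of C3 on the aldehyde carbon C11, giving the hydroxyadamantane F5.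
 - Vinylmagnesium bromide/CeCl3 opens F5 by retro-aldol reaction and adds to the freed endo aldehyde to give the allylic alcohol F6, and acetylation gives the allylic acetate F7.
 - Pd(PPh3)4/HCO2NH4 removes the acetate with hydride delivery to C11 to give the 7-endo-allyl compound F8.
 - Cross metathesis with 2-methylbut-2-ene (second-generation Grubbs catalyst), in which the terminal olefin reacts far faster than the trisubstituted ones, gives racemic 9. From this, 9 is taken by chiral SFC as in step 3.

Step 6.
- What may go wrong: divalent copper may oxidise radical 11 before the 5-exo closure, traces of oxygen may capture radical 10, and facial selectivity at C12 may be poor.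
- Fallback: it sets out from 9 and comes back at 13, replacing oxidative generation and termination by halogen atom transfer.
 - The sodium enolate of 9 is brominated at C3 with NBS to the 3-bromo trione F9.
 - Et3B/air in CH2Cl2 starts a bromine atom-transfer chain through the same radicals 10 to 12. No oxidant competes with ring closure, and radical 12 ends as the tertiary bromide F10.
 - DBU in toluene then eliminates HBr toward a methyl group to give 13.

Step 2.
- What may go wrong: O-geranylation, and a second alkylation at the remaining prenyl-bearing carbon, compete with C-alkylation at a hindered ring carbon.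
- Fallback: it sets out from 3 and comes back at 5 by a Tsuji–Trost dearomatising allylation.
 - Geraniol and methyl chloroformate (pyridine) give geranyl methyl carbonate F11, which is combined with 3 and catalytic Pd(PPh3)4 in THF.
 - Zerovalent palladium ionises the carbonate, and any O-geranyl ether, reversibly, so material should funnel to the C-alkylated product.
 - Attack at the unsubstituted allyl terminus keeps the chain linear.
 - Erosion of the E geometry through allyl isomerisation has to be watched.

Further compounds
F1 | step 5 | 3-geranyl-2,4,6-trihydroxybenzophenone | CC(C)=CCC/C(C)=C/Cc1c(O)cc(O)c(C(=O)c2ccccc2)c1O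
F2 | step 5 | 3-geranyl-5-prenyl-2,4,6-trihydroxybenzophenone | CC(C)=CCC/C(C)=C/Cc1c(O)c(CC=C(C)C)c(O)c(C(=O)c2ccccc2)c1O
F3 | step 5 | 3-acetoxy-3-methyl-2-methylenebutanal | CC(=O)OC(C)(C)C(=C)C=O
F4 | step 5 | rac-2-benzoyl-6-geranyl-6-(2-formyl-3-methylbut-2-enyl)-3,5-dihydroxy-4-prenylcyclohexa-2,4-dien-1-one | CC(C)=CCC1=C(O)C(C/C=C(\C)CCC=C(C)C)(CC(C=O)=C(C)C)C(=O)C(C(=O)c2ccccc2)=C1O
F5 | step 5 | hydroxyadamantane trione, C11 carbinol bridging C3 and C7 (racemic, enantiomer matching 9 drawn, carbinol centre open) | O=C(c1ccccc1)[C@@]12C(=O)[C@]3(CC=C(C)C)C(=O)[C@@](C/C=C(\C)CCC=C(C)C)(C[C@@H](C3O)C1(C)C)C2=O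
F6 | step 5 | 7-endo-(1-hydroxyprop-2-enyl) analogue of 9 (racemic, enantiomer matching 9 drawn) | CC(C)=CCC3=C(O)[C@@]4(C/C=C(\C)CCC=C(C)C)C[C@@H](C(O)C=C)C(C)(C)[C@](C(=O)c1ccccc1)(C4=O)C3=O
F7 | step 5 | 7-endo-(1-acetoxyprop-2-enyl) analogue of 9 (racemic, enantiomer matching 9 drawn) | CC(C)=CCC3=C(O)[C@@]4(C/C=C(\C)CCC=C(C)C)C[C@@H](C(OC(C)=O)C=C)C(C)(C)[C@](C(=O)c1ccccc1)(C4=O)C3=O
F8 | step 5 | 7-endo-allyl analogue of 9 (racemic, enantiomer matching 9 drawn) | CC(C)=CCC3=C(O)[C@@]4(C/C=C(\C)CCC=C(C)C)C[C@@H](CC=C)C(C)(C)[C@](C(=O)c1ccccc1)(C4=O)C3=O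
F9 | step 6 | 3-bromo-3-prenyl-2,4,9-trione derived from 9 (C3 configuration open) | CC(C)=CCC3(Br)C(=O)[C@@]4(C/C=C(\C)CCC=C(C)C)C[C@@H](CC=C(C)C)C(C)(C)[C@](C(=O)c1ccccc1)(C4=O)C3=O
F10 | step 6 | 14-(2-bromopropan-2-yl) analogue of 13 | CC(C)(Br)[C@@H]1C[C@@]23C(=O)[C@@]4(C/C=C(\C)CCC=C(C)C)C[C@@H](C[C@H]2C1(C)C)C(C)(C)[C@](C(=O)c1ccccc1)(C4=O)C3=O
F11 | step 2 | geranyl methyl carbonate | COC(=O)OC/C=C(\C)CCC=C(C)C
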